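**Plan**

1. The retrosynthesis first cuts the O1–C2 ether bond of the dihydropyran (C ring), then the C2–C1' bond between the chroman and the B ring. Last come the side-chain bonds (C6–CMe2 of the 1,1-dimethylallyl group, C2'–CH2 of the prenyl group) and the O–CMe2 / C4a–C4 bonds of the dimethylpyran ring.
2. Enabling feature: C2 is a carbinol-level carbon bonded to O1, to the C3 methylene and to aryl carbon C1'. With O1–C2 opened it is the O–CH2 carbon of a 3-arylpropyl carbamate, which can become a configurationally stable α-oxy lithium carbenoid. C1' (next to the C2' prenyl group, para to the pyran oxygen) is carried as an aryl boronic ester whose aryl group migrates from boron to C2.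
3. A-ring fragment, forward: 7-hydroxychroman-2-one → O7 prenyl ether → lactone opening and O1 silylation → aromatic Claisen shift (1,1-dimethylallyl to C6) → carbamate 9.
4. B-ring fragment, forward: bromo-isovanillin → dimethylpyran ring (propargyl Claisen / oxa-6π) → prenyl group → boronic ester 22. The fragments are joined in step 15; the C ring closes last by Mitsunobu etherification, followed by desilylation.
5. Stereochemistry: the only stereocentre (C2) comes from (−)-sparteine-mediated deprotonation (reagent control). It passes through a stereospecific 1,2-migration to the (R)-carbinol and is inverted to (2S) in the ring closure.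

Key step: step 15

Remark: 1 and 10 are taken as purchasable (1 is otherwise the hydrogenation product of umbelliferone); flavan numbering (O1, C2–C8a, C1'–C6') is used for the target atoms throughout.

**Route**

Step 1
Reactants: 1 7-hydroxychroman-2-one
Product: 2 7-[(3-methylbut-2-en-1-yl)oxy]chroman-2-one
Conditions: prenyl bromide, K2CO3, acetone, reflux
Reagents that add atoms: prenyl bromide, CC(C)=CCBr
Why: Williamson etherification; the lactone keeps O1 masked, so only the O7 phenoxide should be alkylated by the primary allylic bromide.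

Step 2
Reactants: 2 7-[(3-methylbut-2-en-1-yl)oxy]chroman-2-one
Product: 4 methyl 3-{2-[(tert-butyldimethylsilyl)oxy]-4-[(3-methylbut-2-en-1-yl)oxy]phenyl}propanoate, via ring-opened phenol ester 3 (not isolated)
Conditions: MeOH, Et3N (cat.), rt; evaporate; TBSCl, imidazole, DMF, rt
Reagents that add atoms: methanol, CO; tert-butyldimethylsilyl chloride, CC(C)(C)[Si](C)(C)Cl
Why: Base-catalysed methanolysis of the aryl ester (lactone) should free O1 as a phenol, which is silylated at once (imidazole-mediated silylation) before it can re-lactonise, so O1 and O7 are now differentiated.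

Step 3
Reactants: 4 methyl 3-{2-[(tert-butyldimethylsilyl)oxy]-4-[(3-methylbut-2-en-1-yl)oxy]phenyl}propanoate
Product: 6 methyl 3-{2-[(tert-butyldimethylsilyl)oxy]-4-hydroxy-5-(2-methylbut-3-en-2-yl)phenyl}propanoate, via ortho-dienone 5 (not isolated)
Conditions: PhNEt2, 190 °C, sealed tube, Ar
Reagents that add atoms: none
Why: Aromatic Claisen rearrangement ([3,3] shift with allyl inversion) should place the 1,1-dimethylallyl group on the ortho carbon that becomes C6, because the other ortho carbon lies between the prenyloxy and the bulky silyloxy group and the para carbon is blocked; tautomerisation of dienone 5 restores the phenol.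

Step 4
Reactants: 6 methyl 3-{2-[(tert-butyldimethylsilyl)oxy]-4-hydroxy-5-(2-methylbut-3-en-2-yl)phenyl}propanoate
Product: 7 methyl 3-{2-[(tert-butyldimethylsilyl)oxy]-5-(2-methylbut-3-en-2-yl)-4-[(triisopropylsilyl)oxy]phenyl}propanoate
Conditions: TIPSOTf, 2,6-lutidine, CH2Cl2, 0 °C → rt
Reagents that add atoms: triisopropylsilyl triflate, CC(C)[Si](OS(=O)(=O)C(F)(F)F)(C(C)C)C(C)C
Why: Silyl triflate with a hindered pyridine base is the standard silylation for a phenol flanked by a quaternary carbon and should cap O7 as a base-robust TIPS ether.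

Step 5
Reactants: 7 methyl 3-{2-[(tert-butyldimethylsilyl)oxy]-5-(2-methylbut-3-en-2-yl)-4-[(triisopropylsilyl)oxy]phenyl}propanoate
Product: 8 3-{2-[(tert-butyldimethylsilyl)oxy]-5-(2-methylbut-3-en-2-yl)-4-[(triisopropylsilyl)oxy]phenyl}propan-1-ol
Conditions: DIBAL-H, CH2Cl2, −78 → 0 °C; Rochelle salt work-up
Reagents that add atoms: none
Why: Hydride reduction of the methyl ester to the primary alcohol should leave the aryl silyl ethers and the terminal alkene untouched.

Step 6
Reactants: 8 3-{2-[(tert-butyldimethylsilyl)oxy]-5-(2-methylbut-3-en-2-yl)-4-[(triisopropylsilyl)oxy]phenyl}propan-1-ol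
Product: 9 3-{2-[(tert-butyldimethylsilyl)oxy]-5-(2-methylbut-3-en-2-yl)-4-[(triisopropylsilyl)oxy]phenyl}propyl N,N-diisopropylcarbamate
Conditions: i-Pr2NCOCl, Et3N, CH2Cl2, reflux
Reagents that add atoms: N,N-diisopropylcarbamoyl chloride, CC(C)N(C(C)C)C(=O)Cl
Why: O-Carbamoylation of the primary alcohol installs the hindered carbamate that directs and stabilises α-lithiation and later acts as the leaving group.

Step 7
Reactants: 10 2-bromo-5-hydroxy-4-methoxybenzaldehyde
Product: 11 2-bromo-4-methoxy-5-[(2-methylbut-3-yn-2-yl)oxy]benzaldehyde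
Conditions: 3-chloro-3-methylbut-1-yne, DBU, CuCl2·2H2O (cat.), MeCN, 0 °C
Reagents that add atoms: 3-chloro-3-methylbut-1-yne, C#CC(C)(C)Cl
Why: Copper-catalysed propargylic etherification of the only phenol of 10 with the tertiary propargylic chloride should give the 1,1-dimethylpropargyl aryl ether.

Step 8
Reactants: 11 2-bromo-4-methoxy-5-[(2-methylbut-3-yn-2-yl)oxy]benzaldehyde
Product: 15 6-bromo-8-methoxy-2,2-dimethyl-2H-chromene-5-carbaldehyde, via allenyl dienone 12 (not isolated), via ortho-allenylphenol 13 (not isolated), via ortho-quinone methide 14 (not isolated)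
Conditions: PhNEt2, 180 °C
Reagents that add atoms: none
Why: Propargyl Claisen rearrangement to the only free ortho carbon (the other carries OMe), enolisation, [1,5]-hydrogen shift and oxa-6π electrocyclisation should close the 2,2-dimethylpyran ring with unambiguous regiochemistry.

Step 9
Reactants: 15 6-bromo-8-methoxy-2,2-dimethyl-2H-chromene-5-carbaldehyde
Product: 16 (6-bromo-8-methoxy-2,2-dimethyl-2H-chromen-5-yl)methanol
Conditions: NaBH4, MeOH/THF, 0 °C
Reagents that add atoms: none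
Why: Borohydride 1,2-reduction of the aryl aldehyde is chemoselective in the presence of the aryl bromide and the chromene alkene.

Step 10
Reactants: 16 (6-bromo-8-methoxy-2,2-dimethyl-2H-chromen-5-yl)methanol
Product: 17 6-bromo-5-(bromomethyl)-8-methoxy-2,2-dimethyl-2H-chromene
Conditions: CBr4, PPh3, CH2Cl2, 0 °C
Reagents that add atoms: carbon tetrabromide, BrC(Br)(Br)Br
Why: Appel bromination converts the benzylic alcohol into the bromide under neutral conditions that the acid-sensitive chromene tolerates; the electron-rich benzylic bromide is used directly.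

Step 11
Reactants: 17 6-bromo-5-(bromomethyl)-8-methoxy-2,2-dimethyl-2H-chromene
Product: 18 6-bromo-8-methoxy-2,2-dimethyl-5-(3-methylbut-2-en-1-yl)-2H-chromene
Conditions: Me2C=CHMgBr, CuI (10 mol %), THF, −30 → 0 °C
Reagents that add atoms: (2-methylprop-1-en-1-yl)magnesium bromide, CC(C)=C[Mg]Br
Why: Copper-catalysed coupling of the benzylic bromide with the alkenyl Grignard reagent should build the prenyl chain; the aryl bromide does not exchange with an alkenylmagnesium halide at this temperature.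

Step 12
Reactants: 18 6-bromo-8-methoxy-2,2-dimethyl-5-(3-methylbut-2-en-1-yl)-2H-chromene
Product: 19 6-bromo-2,2-dimethyl-5-(3-methylbut-2-en-1-yl)-2H-chromen-8-ol
Conditions: NaSEt, DMF, 120 °C; aq. NH4Cl
Reagents that add atoms: none
Why: SN2 demethylation of the aryl methyl ether by thiolate frees the later 5'-OH without acid, so both alkenes and the electron-rich aryl bromide should survive.

Step 13
Reactants: 19 6-bromo-2,2-dimethyl-5-(3-methylbut-2-en-1-yl)-2H-chromen-8-ol
Product: 20 [(6-bromo-2,2-dimethyl-5-(3-methylbut-2-en-1-yl)-2H-chromen-8-yl)oxy]triisopropylsilane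
Conditions: TIPSCl, imidazole, DMF, rt
Reagents that add atoms: triisopropylsilyl chloride, CC(C)[Si](Cl)(C(C)C)C(C)C
Why: Imidazole-mediated silylation gives a fluoride-labile ether that withstands organolithium reagents and does not direct ortho-metalation.

Step 14
Reactants: 20 [(6-bromo-2,2-dimethyl-5-(3-methylbut-2-en-1-yl)-2H-chromen-8-yl)oxy]triisopropylsilane
Product: 22 triisopropyl{[2,2-dimethyl-5-(3-methylbut-2-en-1-yl)-6-(4,4,5,5-tetramethyl-1,3,2-dioxaborolan-2-yl)-2H-chromen-8-yl]oxy}silane, via aryllithium 21 (not isolated)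
Conditions: n-BuLi, THF, −78 °C; i-PrOBpin, −78 °C → rt; aq. NH4Cl
Reagents that add atoms: 2-isopropoxy-4,4,5,5-tetramethyl-1,3,2-dioxaborolane, CC(C)OB1OC(C)(C)C(C)(C)O1
Why: Bromine–lithium exchange at −78 °C is faster than deprotonation of the benzylic/allylic CH2, and the aryllithium is trapped by the borate to give the pinacol boronic ester at C1'.

Step 15
Reactants: 9 3-{2-[(tert-butyldimethylsilyl)oxy]-5-(2-methylbut-3-en-2-yl)-4-[(triisopropylsilyl)oxy]phenyl}propyl N,N-diisopropylcarbamate; 22 B-ring aryl pinacol boronic ester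
Product: 26 (1R)-3-{2-[(tert-butyldimethylsilyl)oxy]-5-(2-methylbut-3-en-2-yl)-4-[(triisopropylsilyl)oxy]phenyl}-1-{2,2-dimethyl-5-(3-methylbut-2-en-1-yl)-8-[(triisopropylsilyl)oxy]-2H-chromen-6-yl}propan-1-ol, via (S)-α-lithio carbamate 23 (not isolated), via lithium boronate complex 24 (not isolated), via (R)-benzylic pinacol boronic ester 25 (not isolated)
Conditions: 9 (1.3 equiv), s-BuLi, (−)-sparteine, Et2O, −78 °C, 5 h; 22, −78 °C, 1 h; then 35 °C, 16 h; then 2 M NaOH, 30% H2O2, THF, 0 °C → rt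
Reagents that add atoms: hydrogen peroxide, OO
Why: s-BuLi/(−)-sparteine removes the pro-S hydrogen at the O–CH2 carbon of 9 (carbonyl-directed, complex-induced deprotonation) to give the configurationally stable (S)-lithium carbenoid 23, which boronic ester 22 captures with retention as boronate 24; on warming, the B-ring aryl group migrates from boron to carbon anti to the departing carbamate (1,2-metallate rearrangement with inversion), forming the C2–C1' bond in (R)-boronic ester 25, whose C–B bond is oxidised with retention to the (R)-carbinol 26. The closest known reaction type is the lithiation–borylation of primary O-alkyl carbamates with aryl pinacol boronic esters, a Matteson-type homologation. No ring is closed in this step. The new stereocentre (the later C2) is set by reagent control from (−)-sparteine and carried through two stereospecific events, retentive borylation and invertive migration. The step needs lithiation only at the O–CH2 carbon, which the chelating carbamate should secure over the silyl ethers (poor directing groups), the benzylic CH2 and the 1,1-dimethylallyl group (no allylic hydrogen), and it needs aryl rather than pinacol-oxygen migration, which the electron-rich aryl group favours. Because the ortho prenyl group slows boronate formation, the unhindered primary carbenoid is used in slight excess.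

Step 16
Reactants: 26 (R)-carbinol with O1 as TBS ether
Product: 27 2-{(3R)-3-hydroxy-3-[2,2-dimethyl-5-(3-methylbut-2-en-1-yl)-8-[(triisopropylsilyl)oxy]-2H-chromen-6-yl]propyl}-4-(2-methylbut-3-en-2-yl)-5-[(triisopropylsilyl)oxy]phenol
Conditions: K2CO3 (0.3 equiv), MeOH/THF, 0 °C → rt
Reagents that add atoms: none
Why: Carbonate-catalysed methanolysis should cleave the unhindered aryl TBS ether much faster than the two aryl TIPS ethers (one shielded by the quaternary carbon), and loss of a TIPS group would not harm the next step because only O1 can reach C2 intramolecularly.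

Step 17
Reactants: 27 (R)-hydroxy phenol
Product: 28 (2S)-6-(2-methylbut-3-en-2-yl)-7-[(triisopropylsilyl)oxy]-2-{2,2-dimethyl-5-(3-methylbut-2-en-1-yl)-8-[(triisopropylsilyl)oxy]-2H-chromen-6-yl}chromane
Conditions: PPh3, DIAD, toluene (0.01 M), 0 °C → rt
Reagents that add atoms: none
Why: Mitsunobu etherification, in which the O1 phenoxide displaces the oxyphosphonium of the secondary benzylic alcohol in a 6-exo-tet SN2 closure with inversion, should turn the (R)-carbinol into the (2S)-chroman; dilution and a non-polar medium are chosen to suppress ionisation.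

Step 18
Reactants: 28 (2S)-bis-TIPS flavan
Product: 29 Kazinol H, (2S)-2-[8-hydroxy-2,2-dimethyl-5-(3-methylbut-2-en-1-yl)-2H-chromen-6-yl]-6-(2-methylbut-3-en-2-yl)chroman-7-ol
Conditions: TBAF, AcOH, THF, 0 °C → rt
Reagents that add atoms: none
Why: Buffered fluoride should cleave both aryl TIPS ethers without acid, so the prenyl, 1,1-dimethylallyl and chromene units and the benzylic C2–O1 ether stay intact and C2 is not disturbed.

**Compound list**

1 | 7-hydroxychroman-2-one (7-hydroxy-3,4-dihydrocoumarin) | O=C1CCc2ccc(O)cc2O1 | starting material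
2 | 7-[(3-methylbut-2-en-1-yl)oxy]chroman-2-one | O=C1CCc2ccc(OCC=C(C)C)cc2O1 | intermediate
3 | methyl 3-{2-hydroxy-4-[(3-methylbut-2-en-1-yl)oxy]phenyl}propanoate (formed in the flask) | COC(=O)CCc1ccc(OCC=C(C)C)cc1O | intermediate
4 | methyl 3-{2-[(tert-butyldimethylsilyl)oxy]-4-[(3-methylbut-2-en-1-yl)oxy]phenyl}propanoate | COC(=O)CCc1ccc(OCC=C(C)C)cc1O[Si](C)(C)C(C)(C)C | intermediate
5 | methyl 3-[6-(tert-butyldimethylsilyloxy)-3-(2-methylbut-3-en-2-yl)-4-oxocyclohexa-1,5-dien-1-yl]propanoate (ortho-dienone, formed in the flask) | COC(=O)CCC1=CC(C(C)(C)C=C)C(=O)C=C1O[Si](C)(C)C(C)(C)C | intermediate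
6 | methyl 3-{2-[(tert-butyldimethylsilyl)oxy]-4-hydroxy-5-(2-methylbut-3-en-2-yl)phenyl}propanoate | COC(=O)CCc1cc(C(C)(C)C=C)c(O)cc1O[Si](C)(C)C(C)(C)C | intermediate
7 | methyl 3-{2-[(tert-butyldimethylsilyl)oxy]-5-(2-methylbut-3-en-2-yl)-4-[(triisopropylsilyl)oxy]phenyl}propanoate | COC(=O)CCc1cc(C(C)(C)C=C)c(O[Si](C(C)C)(C(C)C)C(C)C)cc1O[Si](C)(C)C(C)(C)C | intermediate
8 | 3-{2-[(tert-butyldimethylsilyl)oxy]-5-(2-methylbut-3-en-2-yl)-4-[(triisopropylsilyl)oxy]phenyl}propan-1-ol | OCCCc1cc(C(C)(C)C=C)c(O[Si](C(C)C)(C(C)C)C(C)C)cc1O[Si](C)(C)C(C)(C)C | intermediate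
9 | 3-{2-[(tert-butyldimethylsilyl)oxy]-5-(2-methylbut-3-en-2-yl)-4-[(triisopropylsilyl)oxy]phenyl}propyl N,N-diisopropylcarbamate | CC(C)N(C(C)C)C(=O)OCCCc1cc(C(C)(C)C=C)c(O[Si](C(C)C)(C(C)C)C(C)C)cc1O[Si](C)(C)C(C)(C)C | intermediate
10 | 2-bromo-5-hydroxy-4-methoxybenzaldehyde | O=Cc1cc(O)c(OC)cc1Br | starting material
11 | 2-bromo-4-methoxy-5-[(2-methylbut-3-yn-2-yl)oxy]benzaldehyde | O=Cc1cc(OC(C)(C)C#C)c(OC)cc1Br | intermediate
12 | 2-bromo-4-methoxy-6-(3-methylbuta-1,2-dien-1-yl)-5-oxocyclohexa-1,3-diene-1-carbaldehyde (allenyl dienone, formed in the flask) | O=CC1=C(Br)C=C(OC)C(=O)C1C=C=C(C)C | intermediate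
13 | 6-bromo-3-hydroxy-4-methoxy-2-(3-methylbuta-1,2-dien-1-yl)benzaldehyde (formed in the flask) | O=Cc1c(C=C=C(C)C)c(O)c(OC)cc1Br | intermediate
14 | 2-bromo-4-methoxy-6-(3-methylbut-2-en-1-ylidene)-5-oxocyclohexa-1,3-diene-1-carbaldehyde (ortho-quinone methide, formed in the flask) | O=CC1=C(Br)C=C(OC)C(=O)C1=CC=C(C)C | intermediate
15 | 6-bromo-8-methoxy-2,2-dimethyl-2H-chromene-5-carbaldehyde | O=Cc1c(Br)cc(OC)c2OC(C)(C)C=Cc12 | intermediate
16 | (6-bromo-8-methoxy-2,2-dimethyl-2H-chromen-5-yl)methanol | OCc1c(Br)cc(OC)c2OC(C)(C)C=Cc12 | intermediate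
17 | 6-bromo-5-(bromomethyl)-8-methoxy-2,2-dimethyl-2H-chromene | BrCc1c(Br)cc(OC)c2OC(C)(C)C=Cc12 | intermediate
18 | 6-bromo-8-methoxy-2,2-dimethyl-5-(3-methylbut-2-en-1-yl)-2H-chromene | CC(C)=CCc1c(Br)cc(OC)c2OC(C)(C)C=Cc12 | intermediate
19 | 6-bromo-2,2-dimethyl-5-(3-methylbut-2-en-1-yl)-2H-chromen-8-ol | CC(C)=CCc1c(Br)cc(O)c2OC(C)(C)C=Cc12 | intermediate
20 | [(6-bromo-2,2-dimethyl-5-(3-methylbut-2-en-1-yl)-2H-chromen-8-yl)oxy]triisopropylsilane | CC(C)=CCc1c(Br)cc(O[Si](C(C)C)(C(C)C)C(C)C)c2OC(C)(C)C=Cc12 | intermediate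
21 | {2,2-dimethyl-5-(3-methylbut-2-en-1-yl)-8-[(triisopropylsilyl)oxy]-2H-chromen-6-yl}lithium (formed in the flask) | CC(C)=CCc1c([Li])cc(O[Si](C(C)C)(C(C)C)C(C)C)c2OC(C)(C)C=Cc12 | intermediate
22 | triisopropyl{[2,2-dimethyl-5-(3-methylbut-2-en-1-yl)-6-(4,4,5,5-tetramethyl-1,3,2-dioxaborolan-2-yl)-2H-chromen-8-yl]oxy}silane | CC(C)=CCc1c(B3OC(C)(C)C(C)(C)O3)cc(O[Si](C(C)C)(C(C)C)C(C)C)c2OC(C)(C)C=Cc12 | intermediate
23 | (S)-1-lithio derivative of carbamate 9, lithium on the O–CH carbon (sparteine complex, formed in the flask) | [Li][C@H](OC(=O)N(C(C)C)C(C)C)CCc1cc(C(C)(C)C=C)c(O[Si](C(C)C)(C(C)C)C(C)C)cc1O[Si](C)(C)C(C)(C)C | intermediate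
24 | lithium boronate complex of 23 and 22, (S) at the carbamate carbon (formed in the flask) | [Li+].CC1(C)O[B-](OC1(C)C)(c1cc(O[Si](C(C)C)(C(C)C)C(C)C)c2OC(C)(C)C=Cc2c1CC=C(C)C)[C@H](OC(=O)N(C(C)C)C(C)C)CCc1cc(C(C)(C)C=C)c(O[Si](C(C)C)(C(C)C)C(C)C)cc1O[Si](C)(C)C(C)(C)C | intermediate
25 | (R)-secondary benzylic pinacol boronic ester, Bpin in place of the OH of 26 (formed in the flask) | CC1(C)OB(OC1(C)C)[C@@H](c1cc(O[Si](C(C)C)(C(C)C)C(C)C)c2OC(C)(C)C=Cc2c1CC=C(C)C)CCc1cc(C(C)(C)C=C)c(O[Si](C(C)C)(C(C)C)C(C)C)cc1O[Si](C)(C)C(C)(C)C | intermediate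
26 | (1R)-3-{2-[(tert-butyldimethylsilyl)oxy]-5-(2-methylbut-3-en-2-yl)-4-[(triisopropylsilyl)oxy]phenyl}-1-{2,2-dimethyl-5-(3-methylbut-2-en-1-yl)-8-[(triisopropylsilyl)oxy]-2H-chromen-6-yl}propan-1-ol | O[C@@H](c1cc(O[Si](C(C)C)(C(C)C)C(C)C)c2OC(C)(C)C=Cc2c1CC=C(C)C)CCc1cc(C(C)(C)C=C)c(O[Si](C(C)C)(C(C)C)C(C)C)cc1O[Si](C)(C)C(C)(C)C | intermediate
27 | 2-{(3R)-3-hydroxy-3-[2,2-dimethyl-5-(3-methylbut-2-en-1-yl)-8-[(triisopropylsilyl)oxy]-2H-chromen-6-yl]propyl}-4-(2-methylbut-3-en-2-yl)-5-[(triisopropylsilyl)oxy]phenol | O[C@@H](c1cc(O[Si](C(C)C)(C(C)C)C(C)C)c2OC(C)(C)C=Cc2c1CC=C(C)C)CCc1cc(C(C)(C)C=C)c(O[Si](C(C)C)(C(C)C)C(C)C)cc1O | intermediate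
28 | (2S)-6-(2-methylbut-3-en-2-yl)-7-[(triisopropylsilyl)oxy]-2-{2,2-dimethyl-5-(3-methylbut-2-en-1-yl)-8-[(triisopropylsilyl)oxy]-2H-chromen-6-yl}chromane | C=CC(C)(C)c1cc2c(cc1O[Si](C(C)C)(C(C)C)C(C)C)O[C@H](c1cc(O[Si](C(C)C)(C(C)C)C(C)C)c3c(c1CC=C(C)C)C=CC(C)(C)O3)CC2 | intermediate
29 | Kazinol H, (2S)-2-[8-hydroxy-2,2-dimethyl-5-(3-methylbut-2-en-1-yl)-2H-chromen-6-yl]-6-(2-methylbut-3-en-2-yl)chroman-7-ol | C=CC(C)(C)c1cc2c(cc1O)O[C@H](c1cc(O)c3c(c1CC=C(C)C)C=CC(C)(C)O3)CC2 | target

**Step count**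

Total: 18 steps. Longest linear sequence: 12 steps (10 → 29, steps 7–18); the A-ring branch (1 → 9) has 6 steps.

**Steps most likely to fail, with fallbacks**

Step 15. The lithium carbenoid may be captured too slowly by the ortho-substituted boronic ester and decompose before the boronate forms, or the boronate may not rearrange cleanly. The fallback makes the C2–C1' bond by acyl substitution and sets the stereocentre by catalytic asymmetric reduction; it sets out from ester 7 and bromide 20 and comes back at 26. Ester 7 is converted with MeNH(OMe)·HCl and i-PrMgCl (THF, −20 °C) into the Weinreb amide F1. Aryllithium 21, made from 20 as in step 14, is added at −78 °C to give the aryl ketone F2. Corey–Bakshi–Shibata reduction with the (S)-oxazaborolidine and catecholborane (toluene, −78 °C, chosen over borane to spare the alkenes) should then give the (R)-carbinol 26.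

Step 3. The [3,3] shift may leak to the other ortho carbon, the prenyl ether may fragment, or the new phenol may add to its own vinyl group at the temperature required. The fallback uses cross-coupling in place of the sigmatropic shift; it sets out from 1 and comes back at 7. Bromination of 1 (NBS, MeCN, 0 °C) at C6, the ortho position not flanked by both oxygens, would give 6-bromo-7-hydroxychroman-2-one F3, and silylation (TIPSCl, imidazole) its TIPS ether F4. A branched-selective Pd-catalysed Suzuki–Miyaura coupling with prenylboronic acid pinacol ester (allyl transfer through its γ-carbon; biarylphosphine-ligated Pd, aq. K3PO4, acidic work-up to re-close the lactone) would give 6-(2-methylbut-3-en-2-yl)-7-[(triisopropylsilyl)oxy]chroman-2-one F5. Methanolysis to the phenol ester F6 and silylation with TBSCl, as in step 2, then give 7.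

Step 17. The activated benzylic alcohol may partly ionise (the cation is stabilised by the para pyran oxygen of the B ring), eroding configurational purity, or may eliminate to the styrene. The fallback closes the ring at aryl carbon C8a so that no bond to C2 is broken; it sets out from 9 and 22 and comes back at 28. Step 15 is run with (+)-sparteine and gives, through the mirror-image (R)-lithio carbamate F7, boronate complex F8 and (S)-boronic ester F9, the (S)-carbinol F10. K2CO3/MeOH frees the (S)-hydroxy phenol F11, and PhNTf2/Et3N triflates only the phenol to give the aryl triflate F12. Pd-catalysed intramolecular C–O coupling (Pd(OAc)2, a bulky di-tert-butyl biarylphosphine, K3PO4, toluene, 80 °C) should then form the O1–C8a bond with retention at C2 and give 28.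

**Further compounds**

F1 | step 15 | 3-{2-[(tert-butyldimethylsilyl)oxy]-5-(2-methylbut-3-en-2-yl)-4-[(triisopropylsilyl)oxy]phenyl}-N-methoxy-N-methylpropanamide | CON(C)C(=O)CCc1cc(C(C)(C)C=C)c(O[Si](C(C)C)(C(C)C)C(C)C)cc1O[Si](C)(C)C(C)(C)C
F2 | step 15 | 3-{2-[(tert-butyldimethylsilyl)oxy]-5-(2-methylbut-3-en-2-yl)-4-[(triisopropylsilyl)oxy]phenyl}-1-{2,2-dimethyl-5-(3-methylbut-2-en-1-yl)-8-[(triisopropylsilyl)oxy]-2H-chromen-6-yl}propan-1-one | O=C(c1cc(O[Si](C(C)C)(C(C)C)C(C)C)c2OC(C)(C)C=Cc2c1CC=C(C)C)CCc1cc(C(C)(C)C=C)c(O[Si](C(C)C)(C(C)C)C(C)C)cc1O[Si](C)(C)C(C)(C)C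
F3 | step 3 | 6-bromo-7-hydroxychroman-2-one | O=C1CCc2cc(Br)c(O)cc2O1
F4 | step 3 | 6-bromo-7-[(triisopropylsilyl)oxy]chroman-2-one | O=C1CCc2cc(Br)c(O[Si](C(C)C)(C(C)C)C(C)C)cc2O1
F5 | step 3 | 6-(2-methylbut-3-en-2-yl)-7-[(triisopropylsilyl)oxy]chroman-2-one | O=C1CCc2cc(C(C)(C)C=C)c(O[Si](C(C)C)(C(C)C)C(C)C)cc2O1
F6 | step 3 | methyl 3-{2-hydroxy-5-(2-methylbut-3-en-2-yl)-4-[(triisopropylsilyl)oxy]phenyl}propanoate | COC(=O)CCc1cc(C(C)(C)C=C)c(O[Si](C(C)C)(C(C)C)C(C)C)cc1O
F7 | step 17 | (R)-1-lithio derivative of carbamate 9 (enantiomer of 23) | [Li][C@@H](OC(=O)N(C(C)C)C(C)C)CCc1cc(C(C)(C)C=C)c(O[Si](C(C)C)(C(C)C)C(C)C)cc1O[Si](C)(C)C(C)(C)C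
F8 | step 17 | lithium boronate complex, (R) at the carbamate carbon (enantiomer of 24) | [Li+].CC1(C)O[B-](OC1(C)C)(c1cc(O[Si](C(C)C)(C(C)C)C(C)C)c2OC(C)(C)C=Cc2c1CC=C(C)C)[C@@H](OC(=O)N(C(C)C)C(C)C)CCc1cc(C(C)(C)C=C)c(O[Si](C(C)C)(C(C)C)C(C)C)cc1O[Si](C)(C)C(C)(C)C
F9 | step 17 | (S)-secondary benzylic pinacol boronic ester (enantiomer of 25) | CC1(C)OB(OC1(C)C)[C@H](c1cc(O[Si](C(C)C)(C(C)C)C(C)C)c2OC(C)(C)C=Cc2c1CC=C(C)C)CCc1cc(C(C)(C)C=C)c(O[Si](C(C)C)(C(C)C)C(C)C)cc1O[Si](C)(C)C(C)(C)C
F10 | step 17 | (1S)-3-{2-[(tert-butyldimethylsilyl)oxy]-5-(2-methylbut-3-en-2-yl)-4-[(triisopropylsilyl)oxy]phenyl}-1-{2,2-dimethyl-5-(3-methylbut-2-en-1-yl)-8-[(triisopropylsilyl)oxy]-2H-chromen-6-yl}propan-1-ol | O[C@H](c1cc(O[Si](C(C)C)(C(C)C)C(C)C)c2OC(C)(C)C=Cc2c1CC=C(C)C)CCc1cc(C(C)(C)C=C)c(O[Si](C(C)C)(C(C)C)C(C)C)cc1O[Si](C)(C)C(C)(C)C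
F11 | step 17 | 2-{(3S)-3-hydroxy-3-[2,2-dimethyl-5-(3-methylbut-2-en-1-yl)-8-[(triisopropylsilyl)oxy]-2H-chromen-6-yl]propyl}-4-(2-methylbut-3-en-2-yl)-5-[(triisopropylsilyl)oxy]phenol | O[C@H](c1cc(O[Si](C(C)C)(C(C)C)C(C)C)c2OC(C)(C)C=Cc2c1CC=C(C)C)CCc1cc(C(C)(C)C=C)c(O[Si](C(C)C)(C(C)C)C(C)C)cc1O
F12 | step 17 | 2-{(3S)-3-hydroxy-3-[2,2-dimethyl-5-(3-methylbut-2-en-1-yl)-8-[(triisopropylsilyl)oxy]-2H-chromen-6-yl]propyl}-4-(2-methylbut-3-en-2-yl)-5-[(triisopropylsilyl)oxy]phenyl trifluoromethanesulfonate | O[C@H](c1cc(O[Si](C(C)C)(C(C)C)C(C)C)c2OC(C)(C)C=Cc2c1CC=C(C)C)CCc1cc(C(C)(C)C=C)c(O[Si](C(C)C)(C(C)C)C(C)C)cc1OS(=O)(=O)C(F)(F)F
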